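Our unit is a time: the halving of a ratio of two species, which we can read from peaks without knowing what else is in the flask.

| flask | starting material | remark | time |
|---|---|---|---|
| north-east | 0.50 M | run made earlier |  |
| south | 2 M | run made earlier |  |
| flask | 1.0 M |  | 8.0 d |

| run | time / d | target / % | isomer of the product / % |
|---|---|---|---|
| north-east | 0.625 | 16 | 4 |
| north-east | 1.67 | 16 | 13 |
| north-east | 3.00 | 10 | 18 |
| north-east | 5.00 | 2 | 19 |
| north-east | 6.00 | 3 | 20 |
| south | 1.25 | 20 | 4 |
| south | 2.50 | 13 | 20 |
| south | 4.00 | 9 | 18 |
| south | 5.00 | 2 | 20 |
| south | 6.00 | 3 | 16 |

(standard deviation of a reading: 2 percentage points)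

* ratio of target to isomer of the product at 1.0 h
* ratio of target to isomer of the product at 8.0 d
* which of target and isomer of the product there is more of at 8.0 d

- the numbers in the tables scatter by 2 percentage points (one standard deviation)

1. Let r be target over isomer of the product. The runs at 0.50 M and 2 M read alike in percent: at 5.00 d, target is 2% and 2%, and isomer 19% and 20%. So we carry their percent curves to the flask.

2. The north-east run reads r = 1.23 at 1.67 d. The readings of both runs at the last two times pool to r = 0.133 around 5.50 d. The time in which r halves, H, therefore reads 1.19 d over that stretch.

3. We solve two extreme versions of the flask. If target and isomer stand balanced, r stays at 0.133 up to 8.0 d. If r keeps halving every H, it reaches 0.0313. A fall that slows ends between a full stop and an unchanged pace, and the north-east target readings of 2% and 3%, with a scatter of 2 percentage points, do not choose between them. Joining the ends by their geometric mean, we commit to r = 0.0646; both ends stand below one, so isomer leads.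

4. The forecast gives 80 at 1.0 h, 0.12 at 8.0 d and isomer of the product ahead. It reads the late flatness as follows: “This suggests an equilibrium”. Its late ratio stands above ours.

The flask gives 131 at 1.0 h, 0.0532 at 8.0 d, and isomer of the product ahead.

    starting material ⇌ other conformer (K = 1.50, k = 0.00840 h⁻¹)
    starting material → target (k = 0.0230 h⁻¹)
    other conformer → isomer of the product (k = 0.0380 h⁻¹)
    target ⇌ isomer of the product (K = 0.470, k = 0.00110 h⁻¹)
    target → over-reaction product (k = 0.0600 h⁻¹)

In the flask at 8.0 d, isomer is made at 0.175 of the rate at which it is used, each step taken net, so it is being used faster than it is made. In the flask, r stood level at 2.09 d and had fallen by 4.23 halvings at 8.0 d, a span of 4.97 times H. Used on the neighbouring flask with 0.60 M of starting material, H read from percent curves gives the same reckoning, r = 0.0646, and that flask gives 0.0532 at 8.0 d.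

The readings are calculated on assumed constants; scatter was added.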